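**Strategy**

Everything rests on disconnecting ring C, the 2,4,5-trimethoxybenzyl ring, at two neighbouring bonds: the bond from the benzylic CH2 to C1 and the C2–O bond. Ring C carries carbon at C1, oxygen at the adjacent C2 and methoxy groups at C4 and C5 placed symmetrically about the C1–C2 bond, which is what arises when a carbon nucleophile and then an oxygen electrophile are delivered to the triple bond of 4,5-dimethoxybenzyne. The key step does this in one operation, joining the finished all-cis oxolane core, as a primary alkylmagnesium bromide with a TBS-protected hydroxymethyl group, to an aryne generated from a 2-iodoaryl 4-chlorobenzenesulfonate.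

Key step: step 11

Assumption: the antipode of the bis(oxazolinyl)carbazole ligand that sends the allyl group to the Re face of the aldehyde is used in step 3 (sense of induction to be confirmed on the first run); the side-chain halide is made as the bromide so that magnesium insertion gives the bromomagnesium reagent.

**Route**

Step 1
Reactants: 1 methyl acrylate; 2 (tert-butyldimethylsilyloxy)acetaldehyde
Product: 3 methyl 4-{[tert-butyl(dimethyl)silyl]oxy}-3-hydroxy-2-methylidenebutanoate (racemic)
Conditions: DABCO (0.5 equiv), excess 1 as solvent, rt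
Reagents that add atoms: none
Why: Morita–Baylis–Hillman reaction, in which the DABCO–acrylate zwitterion adds to the reactive α-silyloxy aldehyde; the carbinol centre forms as a racemate, which is harmless because step 2 removes it.

Step 2
Reactants: 3 methyl 4-{[tert-butyl(dimethyl)silyl]oxy}-3-hydroxy-2-methylidenebutanoate
Product: 4 methyl (2Z)-2-(bromomethyl)-4-{[tert-butyl(dimethyl)silyl]oxy}but-2-enoate
Conditions: NBS, Me2S, CH2Cl2, 0 °C to rt
Reagents that add atoms: N-bromosuccinimide, O=C1CCC(=O)N1Br
Why: Corey–Kim-type activation of the allylic alcohol as an alkoxysulfonium salt and SN2′ attack of bromide should give the transposed conjugated allylic bromide as the favoured Z isomer (silyloxymethyl group trans to the ester).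

Step 3
Reactants: 4 methyl (2Z)-2-(bromomethyl)-4-{[tert-butyl(dimethyl)silyl]oxy}but-2-enoate; 5 3,4,5-trimethoxybenzaldehyde
Product: 7 (4R,5R)-4-({[tert-butyl(dimethyl)silyl]oxy}methyl)-3-methylidene-5-(3,4,5-trimethoxyphenyl)oxolan-2-one (4,5-cis), via syn hydroxy ester 6 (not isolated)
Conditions: CrCl2 (10 mol %), tridentate 1,8-bis(oxazolin-2-yl)carbazole ligand (single antipode, 12 mol %), iPr2NEt (25 mol %), Mn powder (2 equiv), Cp2ZrCl2 (1.2 equiv), THF, rt; aq. NH4Cl, then PPTS (cat.), CH2Cl2, rt to complete ring closure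
Reagents that add atoms: none
Why: Catalytic asymmetric Nozaki–Hiyama–Kishi 2-(alkoxycarbonyl)allylation, in which the allylchromium reacts at its γ-carbon through a closed chair transition state with the γ-substituent trans to the ester, giving the syn adduct 6 and hence the cis lactone, while the chiral ligand on chromium selects the Re face of the aldehyde and so sets both new centres as R.

Step 4
Reactants: 7 (4R,5R)-4-({[tert-butyl(dimethyl)silyl]oxy}methyl)-3-methylidene-5-(3,4,5-trimethoxyphenyl)oxolan-2-one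
Product: 8 (4R,5R)-4-({[tert-butyl(dimethyl)silyl]oxy}methyl)-3-methylidene-5-(3,4,5-trimethoxyphenyl)oxolan-2-ol (anomeric mixture)
Conditions: iBu2AlH (DIBAL-H, 1.2 equiv), CH2Cl2, −78 °C; aq. KNa tartrate
Reagents that add atoms: none
Why: Partial lactone reduction with DIBAL-H, where 1,2-hydride delivery at −78 °C should stop at the aluminium hemiacetal; the new hemiacetal centre is an anomeric mixture that step 5 removes.

Step 5
Reactants: 8 (4R,5R)-4-({[tert-butyl(dimethyl)silyl]oxy}methyl)-3-methylidene-5-(3,4,5-trimethoxyphenyl)oxolan-2-ol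
Product: 9 tert-butyl(dimethyl){[(2R,3R)-4-methylidene-2-(3,4,5-trimethoxyphenyl)oxolan-3-yl]methoxy}silane (2,3-cis)
Conditions: Et3SiH (3 equiv), BF3·OEt2 (1.5 equiv), CH2Cl2, −78 °C; aq. NaHCO3 quench at −78 °C
Reagents that add atoms: none
Why: Ionic hydrogenation of a lactol, in which BF3 ionises the hemiacetal to the oxocarbenium ion and Et3SiH reduces it at the oxygen-bearing carbon at a temperature where the silyl ether and the benzylic C–O bond should be inert.

Step 6
Reactants: 9 tert-butyl(dimethyl){[(2R,3R)-4-methylidene-2-(3,4,5-trimethoxyphenyl)oxolan-3-yl]methoxy}silane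
Product: 11 [(3S,4R,5R)-4-({[tert-butyl(dimethyl)silyl]oxy}methyl)-5-(3,4,5-trimethoxyphenyl)oxolan-3-yl]methanol (all-cis), via B-alkyl-9-BBN adduct 10 (not isolated)
Conditions: 9-BBN (1.5 equiv), THF, 0 °C to rt; then aq. NaOH, 30% H2O2, 0 °C
Reagents that add atoms: hydrogen peroxide, OO
Why: Hydroboration–oxidation, in which the bulky borane adds anti-Markovnikov to the exocyclic alkene from the face opposite the C3 silyloxymethyl and C2 aryl groups, so hydrogen reaches C4 from the open face and the new CH2 arm ends cis to both substituents (new centre S by CIP).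

Step 7
Reactants: 11 [(3S,4R,5R)-4-({[tert-butyl(dimethyl)silyl]oxy}methyl)-5-(3,4,5-trimethoxyphenyl)oxolan-3-yl]methanol
Product: 12 {[(2R,3R,4R)-4-(bromomethyl)-2-(3,4,5-trimethoxyphenyl)oxolan-3-yl]methoxy}(tert-butyl)dimethylsilane (all-cis)
Conditions: CBr4, PPh3, imidazole, CH2Cl2, 0 °C
Reagents that add atoms: tetrabromomethane, BrC(Br)(Br)Br
Why: Appel reaction, in which bromide displaces the alkoxyphosphonium salt of the primary alcohol under buffered conditions that should leave the silyl ether and all stereocentres untouched.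

Step 8
Reactants: 12 {[(2R,3R,4R)-4-(bromomethyl)-2-(3,4,5-trimethoxyphenyl)oxolan-3-yl]methoxy}(tert-butyl)dimethylsilane
Product: 13 {[(3R,4R,5R)-4-({[tert-butyl(dimethyl)silyl]oxy}methyl)-5-(3,4,5-trimethoxyphenyl)oxolan-3-yl]methyl}magnesium bromide (titrated THF solution, used directly)
Conditions: Mg turnings (I2-activated), THF, 40 °C
Reagents that add atoms: magnesium, [Mg]
Why: Grignard formation by insertion of magnesium into a primary C–Br bond; no leaving group sits on the β-carbon, so the reagent should be stable in THF.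

Step 9
Reactants: 14 3,4-dimethoxyphenol
Product: 15 3,4-dimethoxyphenyl 4-chlorobenzenesulfonate
Conditions: 4-ClC6H4SO2Cl, Et3N, DMAP (cat.), CH2Cl2, 0 °C to rt
Reagents that add atoms: 4-chlorobenzenesulfonyl chloride, O=S(=O)(Cl)c1ccc(Cl)cc1
Why: O-Sulfonylation of a phenol under amine base with DMAP catalysis, which also protects the electron-rich phenol from oxidation in the next step.

Step 10
Reactants: 15 3,4-dimethoxyphenyl 4-chlorobenzenesulfonate
Product: 16 2-iodo-4,5-dimethoxyphenyl 4-chlorobenzenesulfonate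
Conditions: NIS, CF3CO2H (cat.), MeCN, rt
Reagents that add atoms: N-iodosuccinimide, O=C1CCC(=O)N1I
Why: Electrophilic aromatic iodination, directed to the only free position para to a methoxy group, which is the carbon ortho to the sulfonyloxy group.

Step 11
Reactants: 13 {[(3R,4R,5R)-4-({[tert-butyl(dimethyl)silyl]oxy}methyl)-5-(3,4,5-trimethoxyphenyl)oxolan-3-yl]methyl}magnesium bromide; 16 2-iodo-4,5-dimethoxyphenyl 4-chlorobenzenesulfonate
Product: 21 2-{[(3R,4R,5R)-4-({[tert-butyl(dimethyl)silyl]oxy}methyl)-5-(3,4,5-trimethoxyphenyl)oxolan-3-yl]methyl}-4,5-dimethoxyphenol, via magnesiated aryl sulfonate 17 (not isolated), via 4,5-dimethoxybenzyne 18 (not isolated), via ortho-arylmagnesium bromide 19 (not isolated), via dimethyl arylboronate 20 (not isolated)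
Conditions: 16 (1.3 equiv), iPrMgCl·LiCl (titrated, equimolar to 16), THF, −78 °C, 30 min; then 13 (1.0 equiv), −78 °C to rt; B(OMe)3 (4 equiv), −78 °C to rt; aq. NaOH, 30% H2O2, 0 °C
Reagents that add atoms: hydrogen peroxide, OO
Why: Proposed new method: iodine–magnesium exchange at −78 °C turns 16 into the ortho-magnesiated sulfonate 17, which on warming expels magnesium 4-chlorobenzenesulfonate to give aryne 18; the primary alkylmagnesium 13 adds across the strained triple bond, forming the CH2–aryl bond and the ortho arylmagnesium 19, which B(OMe)3 captures as boronate 20 and alkaline H2O2 oxidises to the phenol by 1,2-aryl migration from boron to oxygen. The closest known reaction type is the addition of magnesium nucleophiles to arynes released from 2-magnesiated aryl sulfonates, followed by electrophilic quench of the new aryl–magnesium bond; the extension is a functionalised sp3 alkylmagnesium combined with borylation–oxidation. No ring closes and no stereocentre forms, since the three oxolane centres are remote spectators and the carbon bound to magnesium is a CH2 group. Regiochemistry needs no control, because 18 has a mirror plane bisecting the C1–C2 and C4–C5 bonds, so attack at either aryne carbon gives the same 1-alkyl-2-metallo-4,5-dimethoxy arrangement. The selectivity required is capture of 18 by 13 and not by the isopropyl reagent, 17 or 19; it should be secured by finishing the exchange at −78 °C (where 17 does not yet eliminate) before 13 is added, by the higher nucleophilicity of the unhindered primary alkylmagnesium over the hindered aryl species, and by a modest excess of the cheap partner 16.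

Step 12
Reactants: 21 2-{[(3R,4R,5R)-4-({[tert-butyl(dimethyl)silyl]oxy}methyl)-5-(3,4,5-trimethoxyphenyl)oxolan-3-yl]methyl}-4,5-dimethoxyphenol
Product: 22 tert-butyl(dimethyl){[(2R,3R,4R)-4-[(2,4,5-trimethoxyphenyl)methyl]-2-(3,4,5-trimethoxyphenyl)oxolan-3-yl]methoxy}silane
Conditions: MeI, K2CO3, acetone, 50 °C
Reagents that add atoms: iodomethane, CI
Why: Williamson ether synthesis, in which the phenoxide formed with K2CO3 is methylated by MeI in an SN2 reaction that does not affect the silyl ether.

Step 13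
Reactants: 22 tert-butyl(dimethyl){[(2R,3R,4R)-4-[(2,4,5-trimethoxyphenyl)methyl]-2-(3,4,5-trimethoxyphenyl)oxolan-3-yl]methoxy}silane
Product: 23 [(2R,3R,4R)-4-[(2,4,5-trimethoxyphenyl)methyl]-2-(3,4,5-trimethoxyphenyl)oxolan-3-yl]methanol (CNP0238280.1)
Conditions: Bu4NF (TBAF), THF, 0 °C to rt
Reagents that add atoms: none
Why: Fluoride-induced desilylation, driven by the strong Si–F bond, should free the primary alcohol without touching the aryl ethers, the oxolane or any stereocentre.

**Compound list**

1 | methyl acrylate | C=CC(=O)OC | starting material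
2 | (tert-butyldimethylsilyloxy)acetaldehyde | CC(C)(C)[Si](C)(C)OCC=O | starting material
3 | methyl 4-{[tert-butyl(dimethyl)silyl]oxy}-3-hydroxy-2-methylidenebutanoate (racemic) | COC(=O)C(=C)C(O)CO[Si](C)(C)C(C)(C)C | intermediate
4 | methyl (2Z)-2-(bromomethyl)-4-{[tert-butyl(dimethyl)silyl]oxy}but-2-enoate | COC(=O)/C(CBr)=C/CO[Si](C)(C)C(C)(C)C | intermediate
5 | 3,4,5-trimethoxybenzaldehyde | COc1cc(C=O)cc(OC)c1OC | starting material
6 | methyl (3R,4R)-3-({[tert-butyl(dimethyl)silyl]oxy}methyl)-4-hydroxy-2-methylidene-4-(3,4,5-trimethoxyphenyl)butanoate | O[C@@H](c1cc(OC)c(OC)c(OC)c1)[C@@H](CO[Si](C)(C)C(C)(C)C)C(=C)C(=O)OC | intermediate (not isolated)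
7 | (4R,5R)-4-({[tert-butyl(dimethyl)silyl]oxy}methyl)-3-methylidene-5-(3,4,5-trimethoxyphenyl)oxolan-2-one | C=C1C(=O)O[C@@H](c2cc(OC)c(OC)c(OC)c2)[C@H]1CO[Si](C)(C)C(C)(C)C | intermediate
8 | (4R,5R)-4-({[tert-butyl(dimethyl)silyl]oxy}methyl)-3-methylidene-5-(3,4,5-trimethoxyphenyl)oxolan-2-ol (anomeric mixture) | C=C1C(O)O[C@@H](c2cc(OC)c(OC)c(OC)c2)[C@H]1CO[Si](C)(C)C(C)(C)C | intermediate
9 | tert-butyl(dimethyl){[(2R,3R)-4-methylidene-2-(3,4,5-trimethoxyphenyl)oxolan-3-yl]methoxy}silane | C=C1CO[C@@H](c2cc(OC)c(OC)c(OC)c2)[C@H]1CO[Si](C)(C)C(C)(C)C | intermediate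
10 | 9-{[(3R,4R,5R)-4-({[tert-butyl(dimethyl)silyl]oxy}methyl)-5-(3,4,5-trimethoxyphenyl)oxolan-3-yl]methyl}-9-borabicyclo[3.3.1]nonane | B1(C[C@H]2CO[C@@H](c3cc(OC)c(OC)c(OC)c3)[C@H]2CO[Si](C)(C)C(C)(C)C)C2CCCC1CCC2 | intermediate (not isolated)
11 | [(3S,4R,5R)-4-({[tert-butyl(dimethyl)silyl]oxy}methyl)-5-(3,4,5-trimethoxyphenyl)oxolan-3-yl]methanol | OC[C@H]1CO[C@@H](c2cc(OC)c(OC)c(OC)c2)[C@H]1CO[Si](C)(C)C(C)(C)C | intermediate
12 | {[(2R,3R,4R)-4-(bromomethyl)-2-(3,4,5-trimethoxyphenyl)oxolan-3-yl]methoxy}(tert-butyl)dimethylsilane | BrC[C@H]1CO[C@@H](c2cc(OC)c(OC)c(OC)c2)[C@H]1CO[Si](C)(C)C(C)(C)C | intermediate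
13 | {[(3R,4R,5R)-4-({[tert-butyl(dimethyl)silyl]oxy}methyl)-5-(3,4,5-trimethoxyphenyl)oxolan-3-yl]methyl}magnesium bromide | Br[Mg]C[C@H]1CO[C@@H](c2cc(OC)c(OC)c(OC)c2)[C@H]1CO[Si](C)(C)C(C)(C)C | intermediate
14 | 3,4-dimethoxyphenol | COc1ccc(O)cc1OC | starting material
15 | 3,4-dimethoxyphenyl 4-chlorobenzenesulfonate | COc1ccc(OS(=O)(=O)c2ccc(Cl)cc2)cc1OC | intermediate
16 | 2-iodo-4,5-dimethoxyphenyl 4-chlorobenzenesulfonate | COc1cc(I)c(OS(=O)(=O)c2ccc(Cl)cc2)cc1OC | intermediate
17 | {2-[(4-chlorobenzenesulfonyl)oxy]-4,5-dimethoxyphenyl}magnesium chloride | COc1cc([Mg]Cl)c(OS(=O)(=O)c2ccc(Cl)cc2)cc1OC | intermediate (not isolated)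
18 | 4,5-dimethoxybenzyne (1,2-didehydro-4,5-dimethoxybenzene) | COC1=CC#CC=C1OC | intermediate (not isolated)
19 | (2-{[(3R,4R,5R)-4-({[tert-butyl(dimethyl)silyl]oxy}methyl)-5-(3,4,5-trimethoxyphenyl)oxolan-3-yl]methyl}-4,5-dimethoxyphenyl)magnesium bromide | COc1cc([Mg]Br)c(C[C@H]2CO[C@@H](c3cc(OC)c(OC)c(OC)c3)[C@H]2CO[Si](C)(C)C(C)(C)C)cc1OC | intermediate (not isolated)
20 | dimethyl (2-{[(3R,4R,5R)-4-({[tert-butyl(dimethyl)silyl]oxy}methyl)-5-(3,4,5-trimethoxyphenyl)oxolan-3-yl]methyl}-4,5-dimethoxyphenyl)boronate | COc1cc(B(OC)OC)c(C[C@H]2CO[C@@H](c3cc(OC)c(OC)c(OC)c3)[C@H]2CO[Si](C)(C)C(C)(C)C)cc1OC | intermediate (not isolated)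
21 | 2-{[(3R,4R,5R)-4-({[tert-butyl(dimethyl)silyl]oxy}methyl)-5-(3,4,5-trimethoxyphenyl)oxolan-3-yl]methyl}-4,5-dimethoxyphenol | COc1cc(O)c(C[C@H]2CO[C@@H](c3cc(OC)c(OC)c(OC)c3)[C@H]2CO[Si](C)(C)C(C)(C)C)cc1OC | intermediate
22 | tert-butyl(dimethyl){[(2R,3R,4R)-4-[(2,4,5-trimethoxyphenyl)methyl]-2-(3,4,5-trimethoxyphenyl)oxolan-3-yl]methoxy}silane | COc1cc(OC)c(OC)cc1C[C@H]1CO[C@@H](c2cc(OC)c(OC)c(OC)c2)[C@H]1CO[Si](C)(C)C(C)(C)C | intermediate
23 | [(2R,3R,4R)-4-[(2,4,5-trimethoxyphenyl)methyl]-2-(3,4,5-trimethoxyphenyl)oxolan-3-yl]methanol | COc1cc(OC)c(OC)cc1C[C@H]1CO[C@@H](c2cc(OC)c(OC)c(OC)c2)[C@H]1CO | target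

**Step count and risks**

Total step count: 13. Longest linear sequence: 11 steps (steps 1–8, then 11–13); steps 9–10 form the two-step side branch to 16.

Steps most likely to fail:

1. Step 11 (Proposed new method). The aryne may be consumed by the aryl magnesium species present (17 and the adduct 19) faster than by 13, or 19 may be protonated before it is borylated, so the three-component union would stall or give the deoxy arene. The fallback uses known chemistry and sets out from alkene 9. Hydroboration with 9-BBN as in step 6 gives borane 10, which is not oxidised. It is coupled in a B-alkyl Suzuki–Miyaura reaction with commercial 1-bromo-2,4,5-trimethoxybenzene (COc1cc(OC)c(OC)cc1Br) using PdCl2(dppf) and aq. K3PO4 in THF/DMF at 60 °C. This should give aryl ether 22 directly, so the route is rejoined at 22 and only step 13 remains. The fallback makes no compound outside the list (F0).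

2. Step 3. Enantiofacial discrimination, or the syn preference, of the ligated allylchromium carrying a silyloxymethyl group may be insufficient. The fallback sets out from 4 and 5 and replaces asymmetric catalysis by resolution. A ligand-free Barbier-type allylation with stoichiometric CrCl2 in THF at rt keeps the closed, cis-selective transition state but gives racemic material. This passes through 6 together with its mirror image methyl (3S,4S)-3-({[tert-butyl(dimethyl)silyl]oxy}methyl)-4-hydroxy-2-methylidene-4-(3,4,5-trimethoxyphenyl)butanoate F1. After ring closure it gives 7 together with (4S,5S)-4-({[tert-butyl(dimethyl)silyl]oxy}methyl)-3-methylidene-5-(3,4,5-trimethoxyphenyl)oxolan-2-one F2. The enantiomers are separated by preparative chromatography on a chiral stationary phase (amylose tris(3,5-dimethylphenylcarbamate), supercritical CO2/MeOH), and the route resumes at 7.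

3. Step 5. Hydride may add at the exocyclic terminus of the conjugated oxocarbenium ion (over-reduction to a 4-methyl ring), or the Lewis acid may strip the silyl ether or ionise the benzylic C–O bond and scramble that centre. The fallback sets out from lactone 7 and avoids acid altogether. Exhaustive reduction with iBu2AlH (3 equiv, CH2Cl2, −78 to 0 °C) should give (1R,2R)-2-({[tert-butyl(dimethyl)silyl]oxy}methyl)-3-methylidene-1-(3,4,5-trimethoxyphenyl)butane-1,4-diol F3. Selective tosylation of the primary allylic hydroxyl (TsCl, Et3N, DMAP cat., CH2Cl2, −10 °C) gives [(3R,4R)-3-({[tert-butyl(dimethyl)silyl]oxy}methyl)-4-hydroxy-2-methylidene-4-(3,4,5-trimethoxyphenyl)butyl] 4-methylbenzenesulfonate F4. KOtBu in THF at 0 °C then closes the ring by intramolecular Williamson etherification; SN2 and SN2′ attack lead to the same ring and the benzylic C–O bond is never broken. The route is rejoined at 9.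

Further compounds
F0 | step 11 | none | none
F1 | step 3 | methyl (3S,4S)-3-({[tert-butyl(dimethyl)silyl]oxy}methyl)-4-hydroxy-2-methylidene-4-(3,4,5-trimethoxyphenyl)butanoate | O[C@H](c1cc(OC)c(OC)c(OC)c1)[C@H](CO[Si](C)(C)C(C)(C)C)C(=C)C(=O)OC
F2 | step 3 | (4S,5S)-4-({[tert-butyl(dimethyl)silyl]oxy}methyl)-3-methylidene-5-(3,4,5-trimethoxyphenyl)oxolan-2-one | C=C1C(=O)O[C@H](c2cc(OC)c(OC)c(OC)c2)[C@@H]1CO[Si](C)(C)C(C)(C)C
F3 | step 5 | (1R,2R)-2-({[tert-butyl(dimethyl)silyl]oxy}methyl)-3-methylidene-1-(3,4,5-trimethoxyphenyl)butane-1,4-diol | O[C@@H](c1cc(OC)c(OC)c(OC)c1)[C@@H](CO[Si](C)(C)C(C)(C)C)C(=C)CO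
F4 | step 5 | [(3R,4R)-3-({[tert-butyl(dimethyl)silyl]oxy}methyl)-4-hydroxy-2-methylidene-4-(3,4,5-trimethoxyphenyl)butyl] 4-methylbenzenesulfonate | O[C@@H](c1cc(OC)c(OC)c(OC)c1)[C@@H](CO[Si](C)(C)C(C)(C)C)C(=C)COS(=O)(=O)c1ccc(C)cc1
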